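**Retrosynthetic overview**
1. Last C–C bond: sp3–sp2 Negishi coupling of a C13 chromene alkyl iodide (14) with a C14 butenolide vinyl iodide (27), then phenol unmasking.
2. Chromene 14: Au(I) 6-endo hydroarylation of a tertiary aryl propargyl ether, made from the vinyl ether that a Pd-catalysed asymmetric allylic etherification (phenol 4 + carbonate 8) delivers. This sets C2.
3. Phenol 4 comes from o-cresol; carbonate 8 from but-3-yn-1-ol by Zr-catalysed methylalumination.
4. Butenolide 27: Z-selective Ando olefination of an α-silyloxy aldehyde (from (S)-glycidol, which supplies C5) with a homoprenyl phosphonate, then lactonisation.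
5. Ring order: the 2H-chromene ring (step 10) and the butenolide ring (step 22) are formed independently, before the fragments are joined.

In step 7 the ligand antipode is the one that, with the (E)-carbonate, gives the (S)-ether. I could not fix the sense of induction from first principles, so it must be checked on the first batch.

The target is (5R) at the butenolide and (2S) at the chromene, with an E trisubstituted alkene.

---

**Arene fragment**

Step 1
Reactants: 1 o-cresol
Product: 2 2-methyl-1,4-benzoquinone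
Conditions: Fremy's salt (2.2 eq), KH2PO4, H2O/acetone, rt
Reagents that add atoms: potassium nitrosodisulfonate, [O]N(S(=O)(=O)[O-])S(=O)(=O)[O-].[K+].[K+] (supplies the para oxygen)
Why: Teuber oxidation converts a phenol with a free para position into the p-quinone.

Step 2
Reactants: 2 2-methyl-1,4-benzoquinone
Product: 3 2-methylbenzene-1,4-diol
Conditions: Na2S2O4, EtOAc/H2O, rt
Reagents that add atoms: none
Why: Dithionite reduction of a quinone to the hydroquinone is clean and quantitative.

Step 3
Reactants: 3 2-methylbenzene-1,4-diol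
Product: 4 2-methyl-4-[(triisopropylsilyl)oxy]phenol
Conditions: TIPSCl (1.0 eq), imidazole, DMF/CH2Cl2, 0 °C; chromatography
Reagents that add atoms: TIPSCl, CC(C)[Si](Cl)(C(C)C)C(C)C
Why: Silylation with a bulky chloride favours the OH meta to the methyl group, leaving the hindered OH (future O1) free; the minor regioisomer and bis-ether are separated.

**Allylic carbonate**

Step 4
Reactants: 5 but-3-yn-1-ol
Product: 6 (but-3-yn-1-yloxy)(tert-butyl)dimethylsilane
Conditions: TBSCl, imidazole, CH2Cl2, rt
Reagents that add atoms: TBSCl, CC(C)(C)[Si](C)(C)Cl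
Why: Standard silyl protection of a primary alcohol.

Step 5
Reactants: 6
Product: 7 (E)-5-[(tert-butyldimethylsilyl)oxy]-3-methylpent-2-en-1-ol
Conditions: AlMe3, Cp2ZrCl2 (cat.), CH2Cl2, 0 °C to rt; then n-BuLi, (CH2O)n, THF, 0 °C to rt
Reagents that add atoms: AlMe3, C[Al](C)C; paraformaldehyde, C=O
Why: Negishi Zr-catalysed methylalumination is syn with Me to the internal carbon, fixing the E geometry; the alkenylalanate is trapped by formaldehyde.

Step 6
Reactants: 7
Product: 8 (E)-5-[(tert-butyldimethylsilyl)oxy]-3-methylpent-2-en-1-yl methyl carbonate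
Conditions: ClCO2Me, pyridine, DMAP (cat.), CH2Cl2, 0 °C
Reagents that add atoms: methyl chloroformate, COC(=O)Cl
Why: Acylation gives the allylic carbonate, which is the ionisable leaving group for Pd(0).

**Chromene fragment**

Step 7
Reactants: 4 phenol; 8 carbonate
Product: 9 (S)-tert-butyldimethyl{[3-methyl-3-(2-methyl-4-triisopropylsilyloxyphenoxy)pent-4-en-1-yl]oxy}silane
Conditions: Pd2(dba)3·CHCl3 (1–2 mol%), Trost DACH-phenyl ligand (3–6 mol%, antipode giving the (S)-ether), CH2Cl2, rt; stop when 8 is consumed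
Reagents that add atoms: none
Why: Tsuji–Trost asymmetric allylic alkylation: phenoxide attacks the more substituted terminus of the π-allyl-Pd inside the chiral pocket, forming the tertiary ether and the quaternary stereocentre (S).

Step 8
Reactants: 9
Product: 10 (S)-4-[(tert-butyldimethylsilyl)oxy]-2-methyl-2-(2-methyl-4-triisopropylsilyloxyphenoxy)butanal
Conditions: OsO4 (cat.), NaIO4, 2,6-lutidine, dioxane/H2O, rt
Reagents that add atoms: OsO4 (oxygen source, reoxidised by NaIO4), O=[Os](=O)(=O)=O
Why: Lemieux–Johnson cleavage of the only alkene; the resulting α-quaternary aldehyde cannot enolise, so C2 is not at risk.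

Step 9
Reactants: 10
Product: 11 (S)-tert-butyldimethyl{[3-methyl-3-(2-methyl-4-triisopropylsilyloxyphenoxy)pent-4-yn-1-yl]oxy}silane
Conditions: TMSCHN2, LDA, THF, −78 °C to rt
Reagents that add atoms: trimethylsilyldiazomethane, C[Si](C)(C)C=[N+]=[N-] (supplies the terminal alkyne CH)
Why: Colvin rearrangement: the alkylidene carbene undergoes 1,2-H shift to the terminal alkyne under non-protic conditions that spare both silyl ethers.

Step 10
Reactants: 11
Product: 12 (S)-2-{2-[(tert-butyldimethylsilyl)oxy]ethyl}-2,8-dimethyl-6-[(triisopropylsilyl)oxy]-2H-chromene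
Conditions: Ph3PAuNTf2 (2–5 mol%), CH2Cl2, 0 °C to rt
Reagents that add atoms: none
Why: Au(I)-catalysed 6-endo-dig intramolecular hydroarylation at the only free ortho position closes the chromene without breaking the C2–O bond, so the stereocentre is retained (a thermal Claisen route would racemise).

Step 11
Reactants: 12
Product: 13 2-[(S)-2,8-dimethyl-6-(triisopropylsilyloxy)-2H-chromen-2-yl]ethanol
Conditions: CSA (10 mol%), MeOH/CH2Cl2, 0 °C
Reagents that add atoms: none
Why: Acidic methanolysis removes the primary alkyl TBS ether while the aryl TIPS ether, which is acid-stable, survives.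

Step 12
Reactants: 13
Product: 14 (S)-2-(2-iodoethyl)-2,8-dimethyl-6-[(triisopropylsilyl)oxy]-2H-chromene
Conditions: I2, PPh3, imidazole, CH2Cl2, 0 °C to rt
Reagents that add atoms: iodine, II
Why: Appel-type iodination of a primary alcohol under neutral conditions.

**Phosphonate**

Step 13
Reactants: 15 ethyl bromoacetate
Product: 16 ethyl 2-(diphenoxyphosphoryl)acetate
Conditions: (PhO)2P(O)H, Et3N, CH2Cl2, 0 °C to rt
Reagents that add atoms: diphenyl phosphite, O=P(Oc1ccccc1)Oc1ccccc1
Why: Michaelis–Becker-type P-alkylation gives the Ando phosphonate.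

Step 14
Reactants: 16; 17 5-bromo-2-methylpent-2-ene
Product: 18 ethyl 2-(diphenoxyphosphoryl)-6-methylhept-5-enoate (racemic)
Conditions: NaH, NaI (cat.), DMSO, rt to 50 °C
Reagents that add atoms: none
Why: C-alkylation of the stabilised phosphonoacetate anion with a primary halide installs the homoprenyl chain.

**Butenolide fragment**

Step 15
Reactants: 19 (S)-glycidol
Product: 20 (R)-2-{[(4-methoxybenzyl)oxy]methyl}oxirane
Conditions: NaH, PMBCl, TBAI (cat.), THF/DMF, 0 °C to rt
Reagents that add atoms: 4-methoxybenzyl chloride, COc1ccc(CCl)cc1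
Why: Williamson etherification; the Payne rearrangement of glycidol alkoxide is degenerate, so ee is preserved (the descriptor changes from S to R only because of CIP priorities).

Step 16
Reactants: 20
Product: 21 (R)-1-[(4-methoxybenzyl)oxy]pent-4-yn-2-ol
Conditions: lithium acetylide·ethylenediamine, DMSO, rt
Reagents that add atoms: lithium acetylide, [Li]C#C
Why: SN2 opening of the epoxide at the terminal carbon leaves the stereocentre untouched.

Step 17
Reactants: 21
Product: 22 (R,E)-5-iodo-1-[(4-methoxybenzyl)oxy]-4-methylpent-4-en-2-ol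
Conditions: AlMe3 (3 eq), Cp2ZrCl2 (0.3 eq), CH2Cl2, 0 °C to rt; then I2, THF, −30 °C
Reagents that add atoms: AlMe3, C[Al](C)C; iodine, II
Why: Negishi carboalumination–iodinolysis gives the (E)-2-methyl vinyl iodide by syn addition, and tolerates the free alcohol as its aluminium alkoxide.

Step 18
Reactants: 22
Product: 23 (R,E)-tert-butyl({5-iodo-1-[(4-methoxybenzyl)oxy]-4-methylpent-4-en-2-yl}oxy)dimethylsilane
Conditions: TBSCl, imidazole, DMF, rt
Reagents that add atoms: TBSCl, CC(C)(C)[Si](C)(C)Cl
Why: Silylation of the secondary alcohol keeps it masked until lactonisation.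

Step 19
Reactants: 23
Product: 24 (R,E)-2-[(tert-butyldimethylsilyl)oxy]-5-iodo-4-methylpent-4-en-1-ol
Conditions: DDQ, CH2Cl2/pH 7 buffer, 0 °C
Reagents that add atoms: none
Why: Oxidative PMB cleavage is neutral, so the TBS group does not migrate and the vinyl iodide is untouched.

Step 20
Reactants: 24
Product: 25 (R,E)-2-[(tert-butyldimethylsilyl)oxy]-5-iodo-4-methylpent-4-enal
Conditions: Dess–Martin periodinane, NaHCO3, CH2Cl2, 0 °C; used crude
Reagents that add atoms: none
Why: Buffered Dess–Martin oxidation gives the α-silyloxy aldehyde without epimerisation.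

Step 21
Reactants: 25; 18
Product: 26 ethyl (2Z,4R,6E)-4-[(tert-butyldimethylsilyl)oxy]-7-iodo-6-methyl-2-(4-methylpent-3-en-1-yl)hepta-2,6-dienoate
Conditions: 18, NaH, THF, 0 °C; then 25, −78 to 0 °C
Reagents that add atoms: none
Why: Ando-type Z-selective Horner–Wadsworth–Emmons olefination places the ester cis to C4, as required for ring closure.

Step 22
Reactants: 26
Product: 27 (R)-5-[(E)-3-iodo-2-methylallyl]-3-(4-methylpent-3-en-1-yl)furan-2(5H)-one
Conditions: 48% aq. HF/MeCN, 0 °C to rt (PPTS cat., CH2Cl2 if closure is incomplete)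
Reagents that add atoms: none
Why: Desilylation frees the γ-hydroxyl, which lactonises onto the cis ester with loss of EtOH; C5 is the carbinol carbon and is not touched.

**Coupling and end game**

Step 23
Reactants: 14 (1.3 eq); 27
Product: 28 (R)-5-{(E)-5-[(S)-2,8-dimethyl-6-(triisopropylsilyloxy)-2H-chromen-2-yl]-2-methylpent-2-en-1-yl}-3-(4-methylpent-3-en-1-yl)furan-2(5H)-one
Conditions: 14, Zn dust (BrCH2CH2Br/TMSCl-activated), DMA, 40 °C; then 27, Pd(dppf)Cl2·CH2Cl2 (5 mol%), THF, rt
Reagents that add atoms: none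
Why: Negishi sp3–sp2 cross-coupling: the primary alkylzinc iodide couples with retention of the E geometry under base-free conditions that the butenolide and its C5–H tolerate.

Step 24
Reactants: 28
Product: 29 tuberatolide B
Conditions: TBAF/AcOH (1:1), THF, 0 °C, under argon
Reagents that add atoms: none
Why: Buffered fluoride cleaves the aryl silyl ether without base-induced epimerisation or opening of the butenolide.

---

**Compound list**

1 | o-cresol | Cc1ccccc1O | starting material
2 | 2-methyl-1,4-benzoquinone | CC1=CC(=O)C=CC1=O | intermediate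
3 | 2-methylbenzene-1,4-diol | Cc1cc(O)ccc1O | intermediate
4 | 2-methyl-4-(triisopropylsilyloxy)phenol | Cc1cc(O[Si](C(C)C)(C(C)C)C(C)C)ccc1O | intermediate
5 | but-3-yn-1-ol | C#CCCO | starting material
6 | (but-3-yn-1-yloxy)(tert-butyl)dimethylsilane | C#CCCO[Si](C)(C)C(C)(C)C | intermediate
7 | (E)-5-(TBS-oxy)-3-methylpent-2-en-1-ol | OC/C=C(\C)CCO[Si](C)(C)C(C)(C)C | intermediate
8 | (E)-5-(TBS-oxy)-3-methylpent-2-en-1-yl methyl carbonate | COC(=O)OC/C=C(\C)CCO[Si](C)(C)C(C)(C)C | intermediate
9 | (S)-tertiary aryl allyl ether | CC(C)(C)[Si](C)(C)OCC[C@@](Oc1ccc(O[Si](C(C)C)(C(C)C)C(C)C)cc1C)(C)C=C | intermediate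
10 | (S)-α-aryloxy aldehyde | CC(C)(C)[Si](C)(C)OCC[C@@](Oc1ccc(O[Si](C(C)C)(C(C)C)C(C)C)cc1C)(C)C=O | intermediate
11 | (S)-tertiary aryl propargyl ether | CC(C)(C)[Si](C)(C)OCC[C@@](Oc1ccc(O[Si](C(C)C)(C(C)C)C(C)C)cc1C)(C)C#C | intermediate
12 | (S)-2-[2-(TBS-oxy)ethyl]-2,8-dimethyl-6-(TIPS-oxy)-2H-chromene | CC(C)(C)[Si](C)(C)OCC[C@@]1(C)C=Cc2cc(O[Si](C(C)C)(C(C)C)C(C)C)cc(C)c2O1 | intermediate
13 | 2-[(S)-2,8-dimethyl-6-(TIPS-oxy)-2H-chromen-2-yl]ethanol | OCC[C@@]1(C)C=Cc2cc(O[Si](C(C)C)(C(C)C)C(C)C)cc(C)c2O1 | intermediate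
14 | (S)-2-(2-iodoethyl)-2,8-dimethyl-6-(TIPS-oxy)-2H-chromene | ICC[C@@]1(C)C=Cc2cc(O[Si](C(C)C)(C(C)C)C(C)C)cc(C)c2O1 | intermediate
15 | ethyl bromoacetate | CCOC(=O)CBr | starting material
16 | ethyl 2-(diphenoxyphosphoryl)acetate | CCOC(=O)CP(=O)(Oc1ccccc1)Oc1ccccc1 | intermediate
17 | 5-bromo-2-methylpent-2-ene | CC(C)=CCCBr | starting material
18 | ethyl 2-(diphenoxyphosphoryl)-6-methylhept-5-enoate | CCOC(=O)C(CCC=C(C)C)P(=O)(Oc1ccccc1)Oc1ccccc1 | intermediate
19 | (S)-glycidol | OC[C@H]1CO1 | starting material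
20 | (R)-PMB glycidyl ether | COc1ccc(COC[C@H]2CO2)cc1 | intermediate
21 | (R)-1-(PMB-oxy)pent-4-yn-2-ol | COc1ccc(COC[C@H](O)CC#C)cc1 | intermediate
22 | (R,E)-5-iodo-1-(PMB-oxy)-4-methylpent-4-en-2-ol | COc1ccc(COC[C@H](O)C/C(C)=C/I)cc1 | intermediate
23 | (R,E)-2-O-TBS ether of 22 | COc1ccc(COC[C@H](O[Si](C)(C)C(C)(C)C)C/C(C)=C/I)cc1 | intermediate
24 | (R,E)-2-(TBS-oxy)-5-iodo-4-methylpent-4-en-1-ol | OC[C@H](O[Si](C)(C)C(C)(C)C)C/C(C)=C/I | intermediate
25 | (R,E)-2-(TBS-oxy)-5-iodo-4-methylpent-4-enal | O=C[C@H](O[Si](C)(C)C(C)(C)C)C/C(C)=C/I | intermediate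
26 | ethyl (2Z,4R,6E)-4-(TBS-oxy)-7-iodo-6-methyl-2-(4-methylpent-3-enyl)hepta-2,6-dienoate | CCOC(=O)/C(CCC=C(C)C)=C\[C@H](O[Si](C)(C)C(C)(C)C)C/C(C)=C/I | intermediate
27 | (R)-5-[(E)-3-iodo-2-methylallyl]-3-(4-methylpent-3-enyl)furan-2(5H)-one | CC(C)=CCCC1=C[C@@H](C/C(C)=C/I)OC1=O | intermediate
28 | O-TIPS tuberatolide B | CC(C)=CCCC1=C[C@@H](C/C(C)=C/CC[C@@]2(C)C=Cc3cc(O[Si](C(C)C)(C(C)C)C(C)C)cc(C)c3O2)OC1=O | intermediate
29 | tuberatolide B | CC(C)=CCCC1=C[C@@H](C/C(C)=C/CC[C@@]2(C)C=Cc3cc(O)cc(C)c3O2)OC1=O | target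

---

**Totals**
Total steps: 24.
Longest linear sequence: 11 steps (1–3, 7–12, 23, 24; the branch 4–6, 7–12, 23, 24 is also 11). The butenolide branch is 10 (15–22, 23, 24).

**Three steps most likely to fail**

1. Step 7 (Pd-AAA). Risks are the branched/linear ratio and the ee with an ortho-substituted phenol. Fallback: set C2 by Sharpless epoxidation of 7, convert the epoxy alcohol to the epoxy chloride and treat with n-BuLi to get the tertiary propargylic alcohol of predictable configuration. Arylate it by SNAr on a 4-fluoro-3-methylbenzaldehyde-type arene, then turn CHO into OH by Dakin/Baeyer–Villiger oxidation and silylate, rejoining the route at 11.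

2. Step 10 (Au hydroarylation). Risks are ionisation of the tertiary propargylic ether (ee erosion), attack of the silyl ether oxygen on the activated alkyne, and benzofuran by-products. Fallback: from vinyl ether 9, hydroborate and oxidise the vinyl group to the carboxylic acid, close by intramolecular Friedel–Crafts acylation to the chroman-4-one, then NaBH4 reduction and acid dehydration to the chromene. The C2–O bond is never activated in that sequence.

3. Step 23 (Negishi coupling). Risks are sluggish zinc insertion, β-hydride elimination or homocoupling, and butenolide sensitivity. Fallback: couple before the lactone exists. Join 14 with vinyl iodide 23 (PMB/TBS-protected; Negishi, or B-alkyl Suzuki via t-BuLi/B-OMe-9-BBN), then run steps 19–22 on the coupled material so the butenolide is formed last.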